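## Structural features

The target 23 is an ester. Its alcohol part is a cis-fused 2,4,7-trimethyl-octahydrocyclopenta[c]pyridin-6-ol: ring A is the N-methylpiperidine C1–N2–C3–C4–C5–C9, ring B the cyclopentane C5–C6–C7–C8–C9, and the two share the C5–C9 bond. Its acid part is (2E,6S)-8-hydroxy-2,6-dimethyloct-2-enoic acid.

Five contiguous stereocentres run round the bicycle (C4, C5, C9, C8, C7). H4, H5, H9, the C10 methyl and the C7 oxygen all lie on the convex face, so C11 sits on the concave face and the ester oxygen is cis to C10 and trans to the ring A carbons C1 and C4.

The side chain carries an isolated 6S centre, an E-trisubstituted conjugated ester and a free primary alcohol, which must be masked while the hindered secondary ester is made.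

Fragile groups are the tertiary amine, the enoate and, among the intermediates, a 4-substituted cyclopent-2-enone whose γ-hydrogen at C5 makes the only early stereocentre base-labile; C4 and C8 are α to carbonyl groups in the bicyclic intermediates.

The real difficulty lies at C4 and C7. C11 must end on the concave face, which equilibration cannot be trusted to deliver. The C7 oxygen must end cis to the neighbouring methyl, on the face from which a small hydride is expected to arrive.

The key step uses three facts. C9 is β to the C7 carbonyl level through C8. N2, its methyl and C1 are sarcosine less CO2. The chain C3–C4 hangs on C5. An N-CH2 radical at C1 can therefore add to C9 of a 2-methylcyclopentenone, closing ring A as a lactam with a cis fusion that the tether enforces, and leaving C4 and C8 adjustable afterwards.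

## Logic of the disconnections

23 is traced to 22 by replacing the hydroxyl hydrogen with a silyl group (O–Si bond), and 22 is cut between C7 and the ester oxygen into 16 and 21. The cut is made there because the ketone reduction is expected to place the C7 oxygen trans to C10, so the ester bond is formed with inversion. The gain is two fragments of similar size. The demand is an SN2 reaction at a secondary carbon next to a methyl-bearing carbon, in the presence of a tertiary amine.

21 goes back through 20 and 19 to 18 and 17. No carbon–carbon bond is cut: the carboxyl carbon is the E-methyl group of the trisubstituted alkene of 17, and the stereocentre is bought. The forward steps must oxidise only that methyl group and keep the E geometry.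

16 is traced to 15 by returning C3 to the lactam carbonyl and C7 to the ketone (two C–H bonds at C3 and one at C7). This reveals the two carbonyl groups that make the ring closure and the stereochemical corrections possible. One hydride reagent must reduce both groups and attack C7 from the convex face.

15 is traced to 13 by giving up the configuration at C4 (the C4–H bond). The precursor no longer needs any control at this centre. The forward step must set it by kinetic protonation from the convex face while the ketone is masked as its enolate.

13 is cut at C1–C9, with a carboxyl group returned to C1, to give 11. This removes ring A and the stereocentres C9 and C8 in one stroke and leaves a monocyclic enone with a single controlled centre (C5). The forward step needs a nucleophilic radical at C1, closure in the 6-exo mode, and thermodynamic adjustment of C8.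

11 goes back to 10 (acid masked as the tert-butyl ester), 10 to 9 by cutting the C8–C10 bond, and 9 to 8 by removing iodine from C8. The methyl is added late because the chiral cyclopentene building block is sold without it. The coupling must run without base, since C5 is γ to the ketone.

8 is traced to 7 by returning the C7 carbonyl to the allylic alcohol, and 7 is cut at the amide bond N2–C3 into 5 and 6. The alcohol is oxidised only after the ester hydrolysis, so the enone never meets hydroxide. The coupling must tolerate the free hydroxyl.

5 goes back through 4 to 3 by restoring a methoxycarbonyl group on C4, and 3 is cut at C4–C5 into 1 and 2. The C7 oxygen and the C5 configuration are then both bought with 1, and no allylic C–H oxidation is needed. The forward alkylation must attack the allyl terminus remote from the hydroxyl with net retention.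

## Other disconnections considered

Alternative 1: The cut is the ring B bond C5–C9, with ring A thought of as a dihydropyran (oxygen in place of N2, C1 as an N,O-acetal).
- Forward step: the acyclic silyloxy dialdehyde A1 would be treated with N-methylaniline. The enamine formed at the saturated aldehyde C1 would add through C9 to C5 of the tethered enal, whose oxygen closes onto C1, so ring B and the dihydropyran arise together in A2.
- In its favour: mild conditions, and one step that sets C5 and C9 cis and, under the influence of C8, C10 trans to C1. The C7 oxygen already has the configuration of 23, so no inversion is needed; on this point the alternative is better than the chosen plan. C4 would be set late by delivering hydrogen to the convex face of the enol ether, which is at least the equal of the kinetic protonation in step 10.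
- Against it here: A1 carries two adjacent acyclic stereocentres (C7, C8) and an E-enal, which need several steps of asymmetric aldol or crotylation chemistry. The effect of the extra C7 silyloxy group on the closure is open. Nitrogen enters last, by hydrolysis of A2 to the dialdehyde level and double reductive amination with methylamine to A3, a stage at which C9 (α to the C1 aldehyde) can epimerise.
- Comparison: the alternative is polar and partly reversible, the chosen plan radical and irreversible. The chosen plan fixes the cis fusion by a covalent tether and has nitrogen in place from the start; the alternative relies on a transition-state preference. Step counts should be close, because what is saved at the end (no LiAlH4 step, A3 to F4 to 22 by plain acylation) is spent on A1.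

Alternative 2: Two ring B bonds, C7–C8 and C5–C9, are cut, and the C7 oxygen is traced to a ketone carbon excised by Baeyer–Villiger oxidation.
- Forward step: the silyloxy diene A4 and the crotonoyl imide A5 would combine under Cu(OTf)2 and a chiral bis(oxazoline) ligand in an endo Diels–Alder reaction to A6. After hydrolysis of its silyl enol ether and Baeyer–Villiger oxidation with bridgehead migration, A6 would become the bridged lactone A7.
- In its favour: one catalytic enantioselective step fixes C5, C8, C9 and the latent C7. This is better than the chosen plan, which buys C5 and sets C8 and C9 later. The endo rule places C1 cis to the future C4, and the E dienophile places C10 trans to C1. The reaction class is more certain than a radical ring closure.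
- Against it here: A4 is prone to 1,5-hydrogen shifts and dimerisation, and a β-methyl dienophile is sluggish. In the bicycle the C7 oxygen necessarily ends cis to C4, as in 16, so the inversion of step 15 is still needed; here the two plans are equal. Ring A is not formed at all: C11 must be added at C4 by alkylating the enolate of A7, the imide and the lactone must be told apart, both carboxyl carbons reduced, and N2 inserted by double alkylation of methylamine before 16 is reached.
- Comparison: the alternative is stronger in its key step and weaker in step economy, since the chosen plan closes ring A with nitrogen, C3 and C4 already in place.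

Alternative 3: The cut is C4–C5 together with C1–C9, so the three-carbon unit C1–C4(C11)–C3 is removed from an existing cyclopentene.
- Forward step: irradiation of the chelated enol A9 with the cyclopentene A8 would give, by [2+2] cycloaddition and retro-aldol cleavage in the same operation (de Mayo reaction), the 1,5-dialdehyde A10. Double reductive amination with methylamine would then lead to A3.
- In its favour: the whole carbon skeleton appears in one operation. Both new bonds are delivered to the alkene face away from C10 and the silyloxy group, so the cis fusion and its relation to C8 follow from simple sterics. The C7 oxygen and the amine oxidation level are right from the outset, so neither the LiAlH4 step nor the inversion is needed; after the key step this is better than the chosen plan in step count.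
- Against it here: C5 and C9 of A8 differ only through remote substituents, so the orientation of the enol (C4 to C5, or C4 to C9) is not controlled, and the wrong orientation gives a constitutional isomer. Enol–alkene photocycloadditions to unactivated cyclopentenes need a large excess of alkene. In A10 both C9 and C4 are α to aldehydes, so the cis relation at C9 can be lost and C4 is undefined until the reductive amination. A8 needs its own enantioselective synthesis.
- Comparison: regiochemistry is unambiguous in the chosen plan (only C9 is an acceptor) and open in the alternative. The alternative is the shorter on paper. Control of C4 is a late, soft point in both.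

Key step: step 9

Remarks on the chemistry (assumptions):
- 1 is taken as the commercial single enantiomer (the enzymatic desymmetrisation product of the meso diacetate made from cyclopentadiene), and 6 is used as the free base.
- No step before ring closure controls C4, so 4, 5 and 7 to 13, including the cyclisation substrate 11, are carried as pairs of C4 epimers and are named and drawn without a descriptor at that centre.
- The wanted C4 configuration (C11 on the concave face) is treated as the kinetic and not the thermodynamic one, by analogy with iridomyrmecin and its more stable epimer isoiridomyrmecin; step 10 therefore uses kinetic protonation.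

## Route

Step 1
Reactants: 1 (1S,4R)-cis-4-acetoxycyclopent-2-en-1-ol; 2 dimethyl methylmalonate
Product: 3 dimethyl 2-[(1R,4S)-4-hydroxycyclopent-2-en-1-yl]-2-methylpropanedioate
Conditions: 2, NaH, THF, 0 °C; then 1, Pd(PPh3)4 (3 mol%), THF, 45 °C
Reagents that add atoms: none
Why: Tsuji–Trost allylic alkylation: zerovalent palladium ionises the acetate with inversion, and the soft malonate anion attacks the allyl terminus remote from the hydroxyl, again with inversion, so C5 is formed with net retention, cis to the carbinol.

Step 2
Reactants: 3 dimethyl 2-[(1R,4S)-4-hydroxycyclopent-2-en-1-yl]-2-methylpropanedioate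
Product: 4 methyl (2RS)-2-[(1R,4S)-4-hydroxycyclopent-2-en-1-yl]propanoate
Conditions: LiCl, H2O, DMSO, 150 °C
Reagents that add atoms: none
Why: Krapcho dealkoxycarbonylation: chloride demethylates one ester, the carboxylate loses CO2 and the ester enolate is protonated without selectivity, so 4 is a pair of C4 epimers; any bridged lactone formed by acyl transfer to the cis hydroxyl is opened in step 3.

Step 3
Reactants: 4 methyl (2RS)-2-[(1R,4S)-4-hydroxycyclopent-2-en-1-yl]propanoate
Product: 5 (2RS)-2-[(1R,4S)-4-hydroxycyclopent-2-en-1-yl]propanoic acid
Conditions: LiOH·H2O, THF/MeOH/H2O, rt; then 1 M HCl to pH 3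
Reagents that add atoms: lithium hydroxide, [Li+].[OH-]
Why: Ester saponification, placed before the enone exists so that hydroxide never meets a γ-epimerisable cyclopentenone; C5 is not acidic here and the C4 composition is irrelevant.

Step 4
Reactants: 5 (2RS)-2-[(1R,4S)-4-hydroxycyclopent-2-en-1-yl]propanoic acid; 6 sarcosine tert-butyl ester
Product: 7 tert-butyl N-{(2RS)-2-[(1R,4S)-4-hydroxycyclopent-2-en-1-yl]propanoyl}-N-methylglycinate
Conditions: N,N'-diisopropylcarbodiimide, HOBt, CH2Cl2, 0 °C to rt
Reagents that add atoms: none
Why: Carbodiimide/HOBt amide coupling: the secondary amine outcompetes the allylic hydroxyl for the active ester, and the tert-butyl ester keeps the future radical-precursor carboxyl masked.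

Step 5
Reactants: 7 tert-butyl N-{(2RS)-2-[(1R,4S)-4-hydroxycyclopent-2-en-1-yl]propanoyl}-N-methylglycinate
Product: 8 tert-butyl N-methyl-N-{(2RS)-2-[(1R)-4-oxocyclopent-2-en-1-yl]propanoyl}glycinate
Conditions: MnO2 (excess), CH2Cl2, rt
Reagents that add atoms: none
Why: MnO2 oxidises allylic alcohols selectively under neutral conditions, giving the cyclopentenone with C7 as carbonyl and C8=C9 in conjugation without any regiochemical choice; C5, now γ to the ketone, sees no base.

Step 6
Reactants: 8 tert-butyl N-methyl-N-{(2RS)-2-[(1R)-4-oxocyclopent-2-en-1-yl]propanoyl}glycinate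
Product: 9 tert-butyl N-{(2RS)-2-[(1S)-3-iodo-4-oxocyclopent-2-en-1-yl]propanoyl}-N-methylglycinate
Conditions: I2, pyridine/CH2Cl2 (1:1), 0 °C to rt
Reagents that add atoms: iodine, [I][I]
Why: α-Iodination of an enone by the pyridine-mediated addition–iodination–elimination sequence (Baylis–Hillman-type mechanism); only C8 can be iodinated, and the descriptor at C5 changes through priority alone, not through any change in space.

Step 7
Reactants: 9 tert-butyl N-{(2RS)-2-[(1S)-3-iodo-4-oxocyclopent-2-en-1-yl]propanoyl}-N-methylglycinate
Product: 10 tert-butyl N-methyl-N-{(2RS)-2-[(1R)-3-methyl-4-oxocyclopent-2-en-1-yl]propanoyl}glycinate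
Conditions: MeZnCl, Pd2(dba)3 (2.5 mol%), P(2-furyl)3 (10 mol%), THF/DMF, rt
Reagents that add atoms: methylzinc chloride, C[Zn]Cl
Why: Negishi coupling of the alkenyl iodide with MeZnCl puts C10 on C8 at room temperature; no base is present, so C5, the amide and the tert-butyl ester are untouched.

Step 8
Reactants: 10 tert-butyl N-methyl-N-{(2RS)-2-[(1R)-3-methyl-4-oxocyclopent-2-en-1-yl]propanoyl}glycinate
Product: 11 N-methyl-N-{(2RS)-2-[(1R)-3-methyl-4-oxocyclopent-2-en-1-yl]propanoyl}glycine
Conditions: CF3CO2H/CH2Cl2 (1:3), 0 °C to rt; toluene azeotrope
Reagents that add atoms: none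
Why: Acidolysis of the tert-butyl ester with loss of 2-methylpropene frees the glycine carboxyl under conditions that cannot enolise the enone towards C5.

Step 9
Reactants: 11 N-methyl-N-{(2RS)-2-[(1R)-3-methyl-4-oxocyclopent-2-en-1-yl]propanoyl}glycine
Product: 13 (4RS,4aR,7S,7aR)-2,4,7-trimethylhexahydro-1H-cyclopenta[c]pyridine-3,6(2H,4H)-dione, via C8-epimeric keto lactam 12 (not isolated)
Conditions: [Ir(dF(CF3)ppy)2(dtbbpy)]PF6 (2 mol%), K2HPO4 (1.2 equiv), degassed DMF (0.002 M), 450 nm LEDs, 45 °C; then DBU (0.3 equiv), rt
Reagents that add atoms: none
Why: The excited trivalent iridium complex oxidises the carboxylate of 11, CO2 is lost and a nucleophilic N-CH2 radical at C1 results, which adds to the electron-poor β-carbon C9 of the enone; the α-keto radical at C8 is reduced by the divalent iridium complex to the enolate, which is protonated, closing the catalytic cycle. The closest known reaction type is the photoredox decarboxylative radical conjugate addition (Giese reaction) of N-acyl α-amino acids to enones, which is also known in ring-closing form. Ring A closes in the 6-exo-trig mode, C1 attacking C9 with the C9=C8 bond outside the new ring. C9 is controlled by the tether: the chain carrying the radical hangs on C5, so C1 can only reach the face of C9 on which C4 lies, and the fusion is cis. C8 is controlled thermodynamically: where kinetic protonation gives 12 with C10 cis to C1, DBU equilibrates it through the ketone enolate to the trans-2,3-disubstituted cyclopentanone 13. The step needs regioselectivity for C9 over C8, which the polarity match between the nucleophilic radical and the enone β-carbon secures, and chemoselective oxidation of the carboxylate, the only group the excited catalyst can oxidise. It also needs the amide rotamer in which C1 lies on the side of C4; high dilution and gentle warming are chosen so that rotation about the N2–C3 bond can compete with bimolecular capture of a radical formed in the other rotamer. C4 is not touched, and both epimers cyclise.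

Step 10
Reactants: 13 (4RS,4aR,7S,7aR)-2,4,7-trimethylhexahydro-1H-cyclopenta[c]pyridine-3,6(2H,4H)-dione
Product: 15 (4R,4aR,7S,7aR)-2,4,7-trimethylhexahydro-1H-cyclopenta[c]pyridine-3,6(2H,4H)-dione, via dilithium bis-enolate 14 (not isolated)
Conditions: LiN(iPr)2 (3.2 equiv), THF, −78 to −20 °C (13 added slowly); −78 °C, 2,6-di-tert-butyl-4-methylphenol; aq. NH4Cl
Reagents that add atoms: none
Why: Kinetic protonation of a lactam enolate: excess LiN(iPr)2 first turns the ketone into its less substituted (C6) enolate, which protects it, and then removes H4; in the planar bis-enolate 14 the proton reaches C4 from the convex face, anti to the C5–C6 bond, so H4 comes out cis to H5 and C11 on the concave face. Equilibration is avoided because the analogous epimer with the methyl on the convex face is the more stable one in cis-fused iridoid lactones, and C8 keeps its configuration because the hindered methine is not deprotonated under kinetic conditions.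

Step 11
Reactants: 15 (4R,4aR,7S,7aR)-2,4,7-trimethylhexahydro-1H-cyclopenta[c]pyridine-3,6(2H,4H)-dione
Product: 16 (4R,4aS,6S,7S,7aR)-2,4,7-trimethyloctahydro-1H-cyclopenta[c]pyridin-6-ol
Conditions: LiAlH4 (excess), THF, 0 °C to reflux; H2O, aq. NaOH, H2O
Reagents that add atoms: none
Why: LiAlH4 reduces the ketone to the alcohol and the N-methyl lactam to the N-methylpiperidine; the small hydride should reach C7 from the convex face, which also gives the more stable alcohol trans to C10, i.e. the C7 epimer of the target, as the inversion in step 15 requires.

Step 12
Reactants: 17 (S)-citronellol, (3S)-3,7-dimethyloct-6-en-1-ol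
Product: 18 tert-butyl{[(3S)-3,7-dimethyloct-6-en-1-yl]oxy}dimethylsilane
Conditions: TBSCl, imidazole, CH2Cl2, 0 °C to rt
Reagents that add atoms: tert-butyldimethylsilyl chloride, CC(C)(C)[Si](C)(C)Cl
Why: Standard silylation of a primary alcohol; it masks the hydroxyl that would otherwise compete in the Mitsunobu reaction.

Step 13
Reactants: 18 tert-butyl{[(3S)-3,7-dimethyloct-6-en-1-yl]oxy}dimethylsilane
Product: 20 (2E,6S)-8-[(tert-butyldimethylsilyl)oxy]-2,6-dimethyloct-2-enal, via (E)-allylic alcohol 19 (not isolated)
Conditions: SeO2 (0.5 equiv), t-BuOOH, salicylic acid (cat.), CH2Cl2, 0 °C to rt; aq. Na2S2O3 wash; then MnO2, CH2Cl2, rt on the crude mixture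
Reagents that add atoms: selenium dioxide, O=[Se]=O (oxygen donor, turned over by tert-butyl hydroperoxide, CC(C)(C)OO)
Why: Riley allylic oxidation: the ene reaction of SeO2 at the more substituted alkene carbon and a [2,3]-sigmatropic shift functionalise only the E-methyl group; MnO2 then converges alcohol 19 and any aldehyde already present on the E-enal, and the remote stereocentre is not involved.

Step 14
Reactants: 20 (2E,6S)-8-[(tert-butyldimethylsilyl)oxy]-2,6-dimethyloct-2-enal
Product: 21 (2E,6S)-8-[(tert-butyldimethylsilyl)oxy]-2,6-dimethyloct-2-enoic acid
Conditions: NaClO2, NaH2PO4, 2-methylbut-2-ene, t-BuOH/H2O, 0 °C to rt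
Reagents that add atoms: sodium chlorite, [Na+].[O-]Cl=O
Why: Pinnick oxidation converts the enal into the acid without touching the alkene geometry or the silyl ether; the alkene scavenger removes hypochlorous acid.

Step 15
Reactants: 16 (4R,4aS,6S,7S,7aR)-2,4,7-trimethyloctahydro-1H-cyclopenta[c]pyridin-6-ol; 21 (2E,6S)-8-[(tert-butyldimethylsilyl)oxy]-2,6-dimethyloct-2-enoic acid
Product: 22 (4R,4aS,6R,7S,7aR)-2,4,7-trimethyloctahydro-1H-cyclopenta[c]pyridin-6-yl (2E,6S)-8-[(tert-butyldimethylsilyl)oxy]-2,6-dimethyloct-2-enoate
Conditions: PPh3, DIAD, THF, 0 °C to rt
Reagents that add atoms: none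
Why: Mitsunobu esterification: the alkoxyphosphonium ion of 16 is displaced by the carboxylate of 21 in an SN2 reaction with inversion, which places the ester oxygen cis to C10; the E-enoate and the silyl ether are inert and the tertiary amine is tolerated.

Step 16
Reactants: 22 (4R,4aS,6R,7S,7aR)-2,4,7-trimethyloctahydro-1H-cyclopenta[c]pyridin-6-yl (2E,6S)-8-[(tert-butyldimethylsilyl)oxy]-2,6-dimethyloct-2-enoate
Product: 23 (4R,4aS,6R,7S,7aR)-2,4,7-trimethyloctahydro-1H-cyclopenta[c]pyridin-6-yl (2E,6S)-8-hydroxy-2,6-dimethyloct-2-enoate
Conditions: HF·pyridine, THF/pyridine, 0 °C to rt; aq. NaHCO3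
Reagents that add atoms: none
Why: Fluoride-mediated cleavage of the primary silyl ether under buffered acidic conditions that leave the hindered conjugated ester and the amine (as its salt until work-up) untouched.

## Compound list

1 | (1S,4R)-cis-4-acetoxycyclopent-2-en-1-ol | O[C@H]1C[C@@H](OC(C)=O)C=C1 | starting material
2 | dimethyl methylmalonate | COC(=O)C(C)C(=O)OC | starting material
3 | dimethyl 2-[(1R,4S)-4-hydroxycyclopent-2-en-1-yl]-2-methylpropanedioate | O[C@H]1C[C@@H](C(C)(C(=O)OC)C(=O)OC)C=C1 | intermediate
4 | methyl (2RS)-2-[(1R,4S)-4-hydroxycyclopent-2-en-1-yl]propanoate (C4 epimers) | O[C@H]1C[C@@H](C(C)C(=O)OC)C=C1 | intermediate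
5 | (2RS)-2-[(1R,4S)-4-hydroxycyclopent-2-en-1-yl]propanoic acid (C4 epimers) | O[C@H]1C[C@@H](C(C)C(=O)O)C=C1 | intermediate
6 | sarcosine tert-butyl ester | CNCC(=O)OC(C)(C)C | starting material
7 | tert-butyl N-{(2RS)-2-[(1R,4S)-4-hydroxycyclopent-2-en-1-yl]propanoyl}-N-methylglycinate | O[C@H]1C[C@@H](C(C)C(=O)N(C)CC(=O)OC(C)(C)C)C=C1 | intermediate
8 | tert-butyl N-methyl-N-{(2RS)-2-[(1R)-4-oxocyclopent-2-en-1-yl]propanoyl}glycinate | O=C1C[C@@H](C(C)C(=O)N(C)CC(=O)OC(C)(C)C)C=C1 | intermediate
9 | tert-butyl N-{(2RS)-2-[(1S)-3-iodo-4-oxocyclopent-2-en-1-yl]propanoyl}-N-methylglycinate | O=C1C[C@@H](C(C)C(=O)N(C)CC(=O)OC(C)(C)C)C=C1I | intermediate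
10 | tert-butyl N-methyl-N-{(2RS)-2-[(1R)-3-methyl-4-oxocyclopent-2-en-1-yl]propanoyl}glycinate | O=C1C[C@@H](C(C)C(=O)N(C)CC(=O)OC(C)(C)C)C=C1C | intermediate
11 | N-methyl-N-{(2RS)-2-[(1R)-3-methyl-4-oxocyclopent-2-en-1-yl]propanoyl}glycine (cyclisation substrate, C4 epimers) | O=C1C[C@@H](C(C)C(=O)N(C)CC(O)=O)C=C1C | intermediate
12 | (4RS,4aR,7R,7aR)-2,4,7-trimethylhexahydro-1H-cyclopenta[c]pyridine-3,6(2H,4H)-dione (C10 cis to C1; not isolated) | O=C1C[C@@H]2[C@@H](CN(C)C(=O)C2C)[C@H]1C | intermediate
13 | (4RS,4aR,7S,7aR)-2,4,7-trimethylhexahydro-1H-cyclopenta[c]pyridine-3,6(2H,4H)-dione (cis-fused, C10 trans to C1, C4 epimers) | O=C1C[C@@H]2[C@@H](CN(C)C(=O)C2C)[C@@H]1C | intermediate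
14 | dilithium bis-enolate of 13 (C6=C7 and C3=C4 enolates; not isolated) | [Li+].[Li+].[O-]C1=C[C@@H]2[C@@H](CN(C)C([O-])=C2C)[C@@H]1C | intermediate
15 | (4R,4aR,7S,7aR)-2,4,7-trimethylhexahydro-1H-cyclopenta[c]pyridine-3,6(2H,4H)-dione (H4 cis to H5 and H9) | O=C1C[C@@H]2[C@@H](CN(C)C(=O)[C@@H]2C)[C@@H]1C | intermediate
16 | (4R,4aS,6S,7S,7aR)-2,4,7-trimethyloctahydro-1H-cyclopenta[c]pyridin-6-ol (hydroxyl trans to C10) | O[C@H]1C[C@@H]2[C@@H](CN(C)C[C@@H]2C)[C@@H]1C | intermediate
17 | (S)-citronellol, (3S)-3,7-dimethyloct-6-en-1-ol | CC(C)=CCC[C@H](C)CCO | starting material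
18 | tert-butyl{[(3S)-3,7-dimethyloct-6-en-1-yl]oxy}dimethylsilane | CC(C)=CCC[C@H](C)CCO[Si](C)(C)C(C)(C)C | intermediate
19 | (2E,6S)-8-[(tert-butyldimethylsilyl)oxy]-2,6-dimethyloct-2-en-1-ol (not isolated) | C/C(=C\CC[C@H](C)CCO[Si](C)(C)C(C)(C)C)CO | intermediate
20 | (2E,6S)-8-[(tert-butyldimethylsilyl)oxy]-2,6-dimethyloct-2-enal | C/C(=C\CC[C@H](C)CCO[Si](C)(C)C(C)(C)C)C=O | intermediate
21 | (2E,6S)-8-[(tert-butyldimethylsilyl)oxy]-2,6-dimethyloct-2-enoic acid | C/C(=C\CC[C@H](C)CCO[Si](C)(C)C(C)(C)C)C(=O)O | intermediate
22 | (4R,4aS,6R,7S,7aR)-2,4,7-trimethyloctahydro-1H-cyclopenta[c]pyridin-6-yl (2E,6S)-8-[(tert-butyldimethylsilyl)oxy]-2,6-dimethyloct-2-enoate | C/C(=C\CC[C@H](C)CCO[Si](C)(C)C(C)(C)C)C(=O)O[C@@H]1C[C@@H]2[C@@H](CN(C)C[C@@H]2C)[C@@H]1C | intermediate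
23 | (4R,4aS,6R,7S,7aR)-2,4,7-trimethyloctahydro-1H-cyclopenta[c]pyridin-6-yl (2E,6S)-8-hydroxy-2,6-dimethyloct-2-enoate | C/C(=C\CC[C@H](C)CCO)C(=O)O[C@@H]1C[C@@H]2[C@@H](CN(C)C[C@@H]2C)[C@@H]1C | target

## Step count and least certain steps

Total: 16 steps. Longest linear sequence: 13 steps (steps 1 to 11, then 15 and 16); the acid branch (steps 12 to 14) joins at step 15.

Step 9 (key step). The most likely failure is radical formation in the amide rotamer that holds C1 on the side of the C3 oxygen, away from C9. Amide rotation may then be too slow, and the radical would be lost to intermolecular addition to a second enone or to hydrogen abstraction. Sluggish single-electron oxidation of the unbranched glycine-type carboxylate is a second possibility. The fallback sets out from 11. It is esterified with 2-mercaptopyridine N-oxide and N,N'-diisopropylcarbodiimide to the O-acyl thiohydroxamate F1. F1 and Bu3SnH are then added slowly to refluxing toluene, a Barton decarboxylative radical chain. At that temperature amide rotation should be fast relative to hydrogen transfer from the dilute stannane, so both rotamers can feed the 6-exo closure. After DBU equilibration of C8 the sequence returns to the route at 13.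

Step 10. What may go wrong is incomplete deprotonation at the tertiary C4, self-condensation of the ketone enolate, or insufficient discrimination between the two faces in the protonation. The fallback sets out from 13 and removes the ketone first. NaBH4 in methanol reduces only the ketone, from the same face as expected in step 11, to the hydroxy lactam F2. LiN(iPr)2 (2.5 equiv) then forms the alkoxide–enolate, and protonation with the hindered phenol gives the hydroxy lactam with C4 set, F3. LiAlH4 reduces F3 and the sequence returns at 16.

Step 11. The risk is poor facial selectivity of hydride attack at C7, because the C10 methyl and the folded ring A screen opposite faces. The fallback sets out from 15 and uses both alcohols. After the reduction the epimers are separated. The alcohol with the hydroxyl cis to C10, F4, is acylated with retention by 21 under Yamaguchi conditions (2,4,6-trichlorobenzoyl chloride, Et3N, DMAP) and returns at 22, while 16 goes on through step 15.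

Step 15. The risk is elimination of the activated alcohol, or acylation with retention, because the carboxylate must approach C7 past the cis C10 methyl. The fallback sets out from 16. A Mitsunobu reaction with the more acidic 4-nitrobenzoic acid gives the inverted 4-nitrobenzoate F5, and methanolysis (K2CO3, MeOH) gives F4. Yamaguchi esterification of F4 with 21 returns to the route at 22.

Step 13. The risk is a stalled or over-running allylic oxidation (alcohol/aldehyde mixtures, oxidation of a second allylic position, selenium residues). The fallback sets out from 18. Ozonolysis (O3, CH2Cl2, −78 °C; PPh3) gives the aldehyde F6, and a Wittig reaction with 2-(triphenylphosphoranylidene)propanal in warm toluene gives the E-enal, returning to the route at 20.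

## Further compounds

F1 | step 9 | 2-thioxopyridin-1(2H)-yl N-methyl-N-{(2RS)-2-[(1R)-3-methyl-4-oxocyclopent-2-en-1-yl]propanoyl}glycinate | O=C1C[C@@H](C(C)C(=O)N(C)CC(=O)ON2C=CC=CC2=S)C=C1C
F2 | step 10 | (4RS,4aR,6S,7S,7aR)-6-hydroxy-2,4,7-trimethyloctahydro-3H-cyclopenta[c]pyridin-3-one | O[C@H]1C[C@@H]2[C@@H](CN(C)C(=O)C2C)[C@@H]1C
F3 | step 10 | (4R,4aR,6S,7S,7aR)-6-hydroxy-2,4,7-trimethyloctahydro-3H-cyclopenta[c]pyridin-3-one | O[C@H]1C[C@@H]2[C@@H](CN(C)C(=O)[C@@H]2C)[C@@H]1C
F4 | step 11 | (4R,4aS,6R,7S,7aR)-2,4,7-trimethyloctahydro-1H-cyclopenta[c]pyridin-6-ol | O[C@@H]1C[C@@H]2[C@@H](CN(C)C[C@@H]2C)[C@@H]1C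
F5 | step 15 | (4R,4aS,6R,7S,7aR)-2,4,7-trimethyloctahydro-1H-cyclopenta[c]pyridin-6-yl 4-nitrobenzoate | O=C(O[C@@H]1C[C@@H]2[C@@H](CN(C)C[C@@H]2C)[C@@H]1C)c1ccc(cc1)[N+](=O)[O-]
F6 | step 13 | (4S)-6-[(tert-butyldimethylsilyl)oxy]-4-methylhexanal | O=CCC[C@H](C)CCO[Si](C)(C)C(C)(C)C
A1 | alternative 1 | (2E,5R,6S)-5-[(tert-butyldimethylsilyl)oxy]-2,6-dimethyloct-2-enedial | O=C/C(C)=C/C[C@@H](O[Si](C)(C)C(C)(C)C)[C@@H](C)CC=O
A2 | alternative 1 | cis-fused 7-silyloxy nepetalactol-type N-methylanilino acetal | CC(C)(C)[Si](C)(C)O[C@@H]1C[C@@H]2[C@@H]([C@@H](N(C)c3ccccc3)OC=C2C)[C@@H]1C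
A3 | alternative 1 | (4R,4aS,6R,7S,7aR)-6-[(tert-butyldimethylsilyl)oxy]-2,4,7-trimethyloctahydro-1H-cyclopenta[c]pyridine | CC(C)(C)[Si](C)(C)O[C@@H]1C[C@@H]2[C@@H](CN(C)C[C@@H]2C)[C@@H]1C
A4 | alternative 2 | 2-[(tert-butyldimethylsilyl)oxy]cyclopenta-1,3-diene | CC(C)(C)[Si](C)(C)OC1=CCC=C1
A5 | alternative 2 | 3-[(2E)-but-2-enoyl]-1,3-oxazolidin-2-one | C/C=C/C(=O)N1CCOC1=O
A6 | alternative 2 | endo norbornene silyl enol ether imide | CC(C)(C)[Si](C)(C)OC1=C[C@@H]2C[C@H]1[C@@H](C)[C@@H]2C(=O)N3CCOC3=O
A7 | alternative 2 | bridged lactone (2-oxabicyclo[3.2.1]octan-3-one) carrying C10 and the imide | O=C1C[C@@H]2C[C@H](O1)[C@@H](C)[C@@H]2C(=O)N3CCOC3=O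
A8 | alternative 3 | tert-butyldimethyl{[(1R,2S)-2-methylcyclopent-3-en-1-yl]oxy}silane | CC(C)(C)[Si](C)(C)O[C@@H]1CC=C[C@@H]1C
A9 | alternative 3 | (2Z)-3-hydroxy-2-methylprop-2-enal (chelated enol of 2-methylmalondialdehyde) | O/C=C(/C)C=O
A10 | alternative 3 | 7-silyloxy iridodial-type dialdehyde | CC(C)(C)[Si](C)(C)O[C@@H]1C[C@@H]([C@@H](C)C=O)[C@@H](C=O)[C@@H]1C
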